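**Plan**
Retrosynthesis: the target isoflavone is cut first at O1–C8a, which opens ring C to a Z-hydroxymethylene ketone. It is then cut at C2–C3 (formyl carbon removed) and at C3–C1' (ring B removed from a methyl ketone).
Enabling feature: on ring A, C8a (bearing O1) lies para to C6 (bearing the free OH) and ortho to C4a (bearing the C4 carbonyl). Ring A is therefore a hydroquinone monoether, and its O1–C8a bond can be made by two-electron oxidation of a 3-hydroxy-4-methoxyphenyl ketone at the C–H para to the phenol.
Forward: rings A and B are bought as isoacetovanillone and 1-bromo-2,4,5-trimethoxybenzene. C3–C1' is made by Pd-catalysed α-arylation, C2 is added by Claisen formylation, and ring C (the pyranone) closes last at the anode with the 6-OH left free.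
Stereochemistry: the target has no stereocentre. The only stereo-element on the way is the Z geometry of the enol C2=C3 bond, which is set by equilibration to the chelated enol and then locked in ring C.

Key step: step 5

Remark: the target SMILES contains no stereocentre, stereogenic axis or stereogenic double bond, so only one form of the compound exists and no enantiomer has to be selected.

Step 1
Reactants: 1 1-(3-hydroxy-4-methoxyphenyl)ethanone (isoacetovanillone)
Product: 2 1-[3-(benzyloxy)-4-methoxyphenyl]ethanone
Conditions: BnBr (1.1 equiv), K2CO3 (1.5 equiv), DMF, 60 °C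
Reagents that add atoms: benzyl bromide, BrCc1ccccc1
Why: Williamson ether synthesis, in which the phenoxide formed by K2CO3 displaces bromide and the resulting benzyl ether shields the acidic OH from the strong base of step 2 yet is removable later under neutral conditions.

Step 2
Reactants: 2 1-[3-(benzyloxy)-4-methoxyphenyl]ethanone; 3 1-bromo-2,4,5-trimethoxybenzene
Product: 4 1-[3-(benzyloxy)-4-methoxyphenyl]-2-(2,4,5-trimethoxyphenyl)ethanone
Conditions: Pd(OAc)2 (2 mol %), P(t-Bu)3·HBF4 (4 mol %), NaOt-Bu (2.2 equiv), toluene, 80 °C, Ar
Reagents that add atoms: none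
Why: Buchwald–Hartwig-type Pd-catalysed α-arylation of a methyl ketone enolate, in which the bulky electron-rich phosphine enables oxidative addition of the electron-rich bromide, while the ortho-methoxy group and immediate deprotonation of the more acidic product hold the reaction at monoarylation.

Step 3
Reactants: 4 1-[3-(benzyloxy)-4-methoxyphenyl]-2-(2,4,5-trimethoxyphenyl)ethanone
Product: 5 1-(3-hydroxy-4-methoxyphenyl)-2-(2,4,5-trimethoxyphenyl)ethanone
Conditions: H2 (1 atm), 10 % Pd/C, EtOAc–EtOH, rt
Reagents that add atoms: none
Why: catalytic hydrogenolysis of a benzyl aryl ether, placed before the one-carbon extension so that the reducible enol never meets H2/Pd, with the aryl ketone and methyl ethers inert at 1 atm in neutral solvent.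

Step 4
Reactants: 5 1-(3-hydroxy-4-methoxyphenyl)-2-(2,4,5-trimethoxyphenyl)ethanone
Product: 6 (Z)-3-hydroxy-1-(3-hydroxy-4-methoxyphenyl)-2-(2,4,5-trimethoxyphenyl)prop-2-en-1-one
Conditions: NaH (4 equiv), HCO2Et (10 equiv), THF, 0 °C to rt; then 1 M HCl, 0 °C
Reagents that add atoms: ethyl formate, CCOC=O
Why: crossed Claisen condensation (α-formylation of a deoxybenzoin) driven by formation of the stabilised β-dicarbonyl enolate, with the phenol carried as its phenoxide by the extra base, and on acidification the product should settle as the hydrogen-bonded Z enol that has the enol oxygen and the aroyl group on the same side of C2=C3.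

Step 5
Reactants: 6 (Z)-3-hydroxy-1-(3-hydroxy-4-methoxyphenyl)-2-(2,4,5-trimethoxyphenyl)prop-2-en-1-one
Product: 8 6-hydroxy-7-methoxy-3-(2,4,5-trimethoxyphenyl)chromen-4-one, via 8aH-chromene-4,6-dione 7 (not isolated)
Conditions: RVC anode | Pt cathode, undivided cell, anode potential held at the first wave (fixed beforehand by CV), 2.0–2.2 F mol⁻¹, 2,6-lutidine (2 equiv), n-Bu4NPF6 (0.1 M), dry HFIP, 5 mM in 6, Ar, rt
Reagents that add atoms: none
Why: Proposed new method: the phenol of 6, hydrogen-bonded to lutidine, should lose two electrons and one proton at the anode to give a phenoxonium ion with positive charge on the carbons ortho and para to its oxygen; the enol(ate) oxygen, once rotation about C3–C4 releases it from the chelate, adds to the para carbon to form O1–C8a and dienone 7, which tautomerises at once to phenol 8 while the released protons are reduced to H2 at the cathode and lutidine is regenerated. The closest known reaction types are the oxidative cyclisation of 2,3'-dihydroxybenzophenones to 2-hydroxyxanthones, anodic phenol dearomatisation with oxygen nucleophiles, and the anodic catechol/1,3-dicarbonyl benzofuran synthesis in which an enol oxygen closes onto an electrogenerated quinone, but closure of an open-chain enol oxygen on the para C–H of a phenoxonium ion to build a pyranone has not been shown. The single ring formed, pyranone ring C, closes in a six-membered O-to-C(sp2) mode that counts as 6-endo-trig on the C4a=C8a bond of the quinoid cation, and the Z enol geometry keeps the oxygen within reach of C8a. No lasting stereocentre arises, since C8a of 7 forms as a racemate and becomes planar again on rearomatisation. The step needs oxidation of the phenol before the 2,4,5-trimethoxyphenyl ring and the enolate, which is secured by the proton-coupled oxidation at the lowest potential, by potential control and by HFIP hydrogen bonding that raises the potentials of the methoxyarene and enolate sites, and a hole that starts on ring B should be passed on to the phenol. It also needs para rather than ortho closure, favoured by the larger LUMO coefficient and the lower crowding at C8a compared with the carbon wedged between OH and acyl, while high dilution counters phenoxyl dimerisation and the charge limit together with the weak donor character of the vinylogous-ester O1 counters further oxidation of 8.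

**Compound list**
1 | 1-(3-hydroxy-4-methoxyphenyl)ethanone (isoacetovanillone) | CC(=O)c1ccc(OC)c(O)c1 | starting material
2 | 1-[3-(benzyloxy)-4-methoxyphenyl]ethanone | CC(=O)c1ccc(OC)c(OCc2ccccc2)c1 | intermediate
3 | 1-bromo-2,4,5-trimethoxybenzene | COc1cc(OC)c(Br)cc1OC | starting material
4 | 1-[3-(benzyloxy)-4-methoxyphenyl]-2-(2,4,5-trimethoxyphenyl)ethanone | COc1ccc(C(=O)Cc2cc(OC)c(OC)cc2OC)cc1OCc1ccccc1 | intermediate
5 | 1-(3-hydroxy-4-methoxyphenyl)-2-(2,4,5-trimethoxyphenyl)ethanone | COc1ccc(C(=O)Cc2cc(OC)c(OC)cc2OC)cc1O | intermediate
6 | (Z)-3-hydroxy-1-(3-hydroxy-4-methoxyphenyl)-2-(2,4,5-trimethoxyphenyl)prop-2-en-1-one | O/C=C(/c1cc(OC)c(OC)cc1OC)C(=O)c1ccc(OC)c(O)c1 | intermediate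
7 | 7-methoxy-3-(2,4,5-trimethoxyphenyl)-8aH-chromene-4,6-dione (racemic at C8a, transient) | COC1=CC2OC=C(c3cc(OC)c(OC)cc3OC)C(=O)C2=CC1=O | intermediate
8 | 6-hydroxy-7-methoxy-3-(2,4,5-trimethoxyphenyl)chromen-4-one | COc1cc2occ(-c3cc(OC)c(OC)cc3OC)c(=O)c2cc1O | target

**Count**
Total steps: 5. Longest linear sequence: 5 (1 → 2 → 4 → 5 → 6 → 8).

**Steps most likely to fail**

Step 5.
- What may go wrong: electron loss from the trimethoxyphenyl ring or the enolate instead of the phenol, followed by closure onto the wrong arene. Other risks are closure at the ortho instead of the para carbon, dimerisation of the phenoxyl radical, and continued oxidation of the product phenol.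
- Fallback from 5, rejoining at 8 (known chemistry): the oxygen para to the phenol is installed chemically and the ring is then closed by the classical deoxybenzoin method.
- Elbs persulfate oxidation of 5 (K2S2O8, aq KOH, pyridine, 0 °C to rt, N2) should give potassium 4-hydroxy-5-methoxy-2-[(2,4,5-trimethoxyphenyl)acetyl]phenyl sulfate F1.
- Hydrolysis (aq HCl, 80 °C) should free 1-(2,5-dihydroxy-4-methoxyphenyl)-2-(2,4,5-trimethoxyphenyl)ethanone F2.
- Formylative cyclisation with BF3·OEt2, DMF and MsCl, which tolerates free phenols, should close the pyranone to 8.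

Step 2.
- What may go wrong: slow oxidative addition of the electron-rich, ortho-substituted bromide, so that aldol self-condensation of the methyl ketone and catalyst decay take over, or a second arylation.
- Fallback from 2, rejoining at 6: the C3–C1' bond is made by a 1,2-aryl shift instead of a cross-coupling.
- Claisen–Schmidt condensation of 2 with commercial 2,4,5-trimethoxybenzaldehyde (KOH, EtOH) should give (E)-1-[3-(benzyloxy)-4-methoxyphenyl]-3-(2,4,5-trimethoxyphenyl)prop-2-en-1-one F3.
- Oxidative rearrangement with Tl(NO3)3·3H2O in MeOH/CH(OMe)3 moves the electron-rich aryl group to the α-carbon. This should give racemic 1-[3-(benzyloxy)-4-methoxyphenyl]-3,3-dimethoxy-2-(2,4,5-trimethoxyphenyl)propan-1-one F4.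
- Hydrogenolysis (H2, Pd/C) of the acetal-masked compound should give 1-(3-hydroxy-4-methoxyphenyl)-3,3-dimethoxy-2-(2,4,5-trimethoxyphenyl)propan-1-one F5.
- Mild acid hydrolysis (aq HCl, THF) should release enol 6.

Step 4.
- What may go wrong: sluggish condensation of the poorly soluble phenoxide–enolate dianion, with base-induced decomposition of ethyl formate outrunning C-formylation.
- Fallback from 4, rejoining at 6: the carbon is introduced under neutral conditions on the protected ketone and the phenol is freed afterwards.
- Heating 4 with DMF dimethyl acetal (toluene, 110 °C) should give 1-[3-(benzyloxy)-4-methoxyphenyl]-3-(dimethylamino)-2-(2,4,5-trimethoxyphenyl)prop-2-en-1-one F6. Its E/Z composition does not matter because hydrolysis erases it.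
- Hydrogenolysis (H2, Pd/C, EtOAc), to which the push–pull enaminone should be inert, should give 3-(dimethylamino)-1-(3-hydroxy-4-methoxyphenyl)-2-(2,4,5-trimethoxyphenyl)prop-2-en-1-one F7.
- Aqueous acid (1 M HCl, THF, rt) should hydrolyse F7 to 6.

**Further compounds**
F1 | step 5 | potassium 4-hydroxy-5-methoxy-2-[(2,4,5-trimethoxyphenyl)acetyl]phenyl sulfate | COc1cc(OS(=O)(=O)[O-])c(C(=O)Cc2cc(OC)c(OC)cc2OC)cc1O.[K+]
F2 | step 5 | 1-(2,5-dihydroxy-4-methoxyphenyl)-2-(2,4,5-trimethoxyphenyl)ethanone | COc1cc(O)c(C(=O)Cc2cc(OC)c(OC)cc2OC)cc1O
F3 | step 2 | (E)-1-[3-(benzyloxy)-4-methoxyphenyl]-3-(2,4,5-trimethoxyphenyl)prop-2-en-1-one | COc1ccc(C(=O)/C=C/c2cc(OC)c(OC)cc2OC)cc1OCc1ccccc1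
F4 | step 2 | 1-[3-(benzyloxy)-4-methoxyphenyl]-3,3-dimethoxy-2-(2,4,5-trimethoxyphenyl)propan-1-one (racemic) | COc1ccc(C(=O)C(C(OC)OC)c2cc(OC)c(OC)cc2OC)cc1OCc1ccccc1
F5 | step 2 | 1-(3-hydroxy-4-methoxyphenyl)-3,3-dimethoxy-2-(2,4,5-trimethoxyphenyl)propan-1-one (racemic) | COc1ccc(C(=O)C(C(OC)OC)c2cc(OC)c(OC)cc2OC)cc1O
F6 | step 4 | 1-[3-(benzyloxy)-4-methoxyphenyl]-3-(dimethylamino)-2-(2,4,5-trimethoxyphenyl)prop-2-en-1-one (E/Z mixture) | CN(C)C=C(c1cc(OC)c(OC)cc1OC)C(=O)c1ccc(OC)c(OCc2ccccc2)c1
F7 | step 4 | 3-(dimethylamino)-1-(3-hydroxy-4-methoxyphenyl)-2-(2,4,5-trimethoxyphenyl)prop-2-en-1-one (E/Z mixture) | CN(C)C=C(c1cc(OC)c(OC)cc1OC)C(=O)c1ccc(OC)c(O)c1
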